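(The runs stem from a simulated flask from invented constants.)

G is the substrate, E the product, D the gas and Q the catalyst.

| flask | G | D | Q | remark | time |
|---|---|---|---|---|---|
| epsilon | 0.029 M | 26 mM (held) | 1 mol% | run made earlier |  |
| beta | 0.043 M | 26 mM (held) | 1 mol% | run made earlier |  |
| flask | 0.057 M | 26 mM (held) | 1 mol% |  | 2.5 min |

- epsilon (time / s: E / %, G / %): 10.0: 0, 66.1; 15.0: 2.5, 53.6; 20.0: 4.6, 42.3; 30.0: 6.3, 26.0; 50.0: 14.0, 9.7; 80.0: 27.6, 3.0; 120: 43.1, 0
- beta (time / s: E / %, G / %): 15.0: 0.9, 36.2; 30.0: 7.4, 12.3; 50.0: 20.7, 3.4; 60.0: 24.8, 0; 80.0: 35.3, 0.7; 90.0: 41.1, 0; 120: 55.0, 0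

(standard deviation of a reading: 1 percentage point)

- the analysis behind the earlier runs scatters by 1 percentage point, standard deviation
- at the start none of D is in solution

1. the E standing at 2.5 min, as a percentage of the G charged
2. the change that raises the amount of E at 2.5 min, in percent of the G charged most ("none" if none brings more than 2 percentage points) (north / south-east / south-west / none)
3. amount of E at 2.5 min, in percent of the G charged, after south-west

- north: doubling the transfer coefficient of D, all else as stated
- south-east: doubling the saturation concentration of D, all else as stated
- south-west: doubling the amount of Q, all else as stated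

I start from the amounts. In the beta run at 50.0 s, G stands at 3.4% and E at 20.7%, so 75.9% of the charge sits in an unseen form, X. I take two times from the readings: τG, in which G falls by a factor e, and τX, in which X does so after G has nearly gone.

| run | τG | τX | τX/τG |
|---|---|---|---|
| epsilon | 20.5 s | 239 s | 11.7 |
| beta | 14.8 s | 134 s | 9.05 |

Dividing one by the other removes the clock, and from beta, the run nearer the flask, I carry the reading ρ = 9.05, the number of G lifetimes in one X lifetime. The product of τG and the G charged stays close between runs, so I put the flask at τG = 11.2 s and τX = 101 s. Beta's X line starts after a lag of 13.1 s, so I expect 74.2% E at 2.5 min. With τX about ten times τG, X to E is the slower of these two stages in my reckoning for the flask.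

The forecast gives 75%, south-west as the best change and 92% after it, holding that “transfer is not limiting”.

The flask gives 72.3%. The best change is south-east, which gains 22 percentage points, against 17 points for south-west, reaching 89.4%, and 10 points for north.

    J + Q + X → Q + E (k = 1120 M⁻² s⁻¹)
    D ⇌ J, rate k2*(csat - [J]) (kL = 0.0329 s⁻¹)
    G + Q → Q + X (k = 157 M⁻¹ s⁻¹)

Here J is dissolved D, and in the flask it stands at 0.0186 M at 2.50 min, below the saturation value of 26 mM. The flask's own table gives τX = 94.7 s over the second half of the time, which is 8.46 of my τG against the carried ρ of 9.05. For the same flask read at 40 s, my τG gives 2.78% G left, and it holds 2.79%. With τX taken as ρ times τG, and my lag, I reckon 23.3% E, and it holds 17.1%, with 80.1% still X.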